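I decided to reckon these flasks by one number, a rate constant carried per unit of catalyst, and to read it from the two earlier runs.

| flask | starting material | catalyst | temperature | remark | time |
|---|---|---|---|---|---|
| Monday's | 20 mM | 0.36 mol% | 55 °C | run made earlier |  |
| Saturday's | 20 mM | 6.6 mol% | 66 °C | run made earlier |  |
| dusk | 20 mM | 8 mol% | 60 °C |  | 12 h |
| noon | 20 mM | 0.6 mol% | 60 °C |  | 12 h |
| midnight | 20 mM | 1.8 mol% | 60 °C |  | 12 h |
| winter | 20 mM | 1.2 mol% | 60 °C |  | 12 h |

| run | time / h | target / % |
|---|---|---|
| Monday's | 1.33 | 0.2 |
| Monday's | 2.50 | 0 |
| Monday's | 4.00 | 1.7 |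
| Monday's | 5.00 | 1.3 |
| Monday's | 6.00 | 1.6 |
| Saturday's | 0.500 | 3.3 |
| Saturday's | 1.50 | 14.1 |
| Saturday's | 3.00 | 36.3 |
| Saturday's | 4.00 | 45.4 |
| Saturday's | 6.00 | 64.2 |

(readings scatter by 1 percentage point)

1. the flasks by amount of target, in percent of the starting material charged, highest first, at 12 h (dusk / noon / midnight / winter)
2. the amount of target, in percent of the starting material charged of the flask you put first, at 12 h
3. the amount of target, in percent of the starting material charged of the flask you put last, at 12 h



1. Saturday's target comes after a lag, then runs straight. For a first-order step, the logarithm of the charge over what is not yet target grows linearly with time. It stood at 0.451 at 3.00 h and at 1.03 at 6.00 h, so the slope was 0.192 h⁻¹. Drawn back to zero, that line gives a lag of 0.652 h. I replaced the curved start by this flat delay.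

2. Saturday's flask held [catalyst] = 1.32 mM. I took the catalyst as unchanged, which makes the step pseudo-first-order, and dividing gave 0.0404 L mol⁻¹ s⁻¹ at 66 °C.

3. Monday's readings are small against their scatter, so I took the mean of the last three, 1.53%, at their mean time of 5.00 h. I kept Saturday's lag, though a cooler flask may lag longer. That gave 0.00353 h⁻¹, or 0.0136 L mol⁻¹ s⁻¹ once divided by [catalyst], at 55 °C.

4. I took the logarithm of this constant as straight in temperature. Then 60 °C lies 0.455 of the way from Monday's to Saturday's, which gives 0.0223 L mol⁻¹ s⁻¹: the catalyst constant, the first-order constant divided by [catalyst] at 60 °C.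

5. Target is the whole minus the exponential of the catalyst constant times [catalyst] times the time after the lag, with a minus sign. Dusk, at 1.60 mM, comes to 76.7%. Noon, at 0.120 mM, comes to 10.4%. In this reckoning the flasks rank by loading: dusk has more than the others, noon less, and midnight more than winter.

The forecast gave dusk > midnight > winter > noon, with 73% and 9%, and said: “Allowing about 1 h of lag leaves roughly 11 h of effective time.” My dusk figure stood higher.

The flasks gave dusk > midnight > winter > noon, with dusk at 78.4% and noon at 11.0%.

    starting material → intermediate (k = 2.18 × 10⁻⁴ s⁻¹, Ea = 111 kJ mol⁻¹)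
    catalyst + intermediate → catalyst + target (k = 0.0251 L mol⁻¹ s⁻¹, Ea = 71.0 kJ mol⁻¹)
    (constants at 60 °C)

At 12.0 h, dusk held 78.4% as target and 21.6% as intermediate, with its catalyst at 100% of the charge. The catalyst constant had put dusk's first-order constant at 0.128 h⁻¹, and my 76.7% lies 1.7 percentage points under the flask. A neighbouring flask is dusk at 50 mM of starting material with the same loading, so its [catalyst] is 4.00 mM. The same constant and lag give 97.4%. That flask gave 97.6% of target, with 2.41% still intermediate.

All runs were generated by integration with made-up constants; noise was put on by code.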